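**Compound numbering used throughout:** 1–14 bromide/pyranone branch, 15–19 alkyne branch, 20–24 key step, 25–28 elaboration of the flavone half, 29–32 chromone branch, 33 protected biflavonoid, 34 target.

## The problem

Compound 34 is an unsymmetrical biflavonoid in which a (2S)-5-hydroxy-7-methoxyflavanone and a 5,7-dihydroxyflavone are joined by a diaryl ether between C3' of the flavanone ring B and the 4'-oxygen of the flavone ring B. The only stereocentre is C2 of the flavanone; it is benzylic, carries the ring oxygen and lies β to the C4 ketone, so base or strong acid opens ring C to the 2'-hydroxychalcone and racemises it. Nothing else in the molecule can direct it, so it has to be set by a catalyst, late, and be followed only by neutral chemistry. Four phenols must end free and one oxygen as a methyl ether; two of the phenols are chelated to a carbonyl and slow to protect, and the methyl ether is best carried in from the start. The diaryl ether links two electron-rich rings beside a second oxygen, a poor site for a late copper or palladium coupling but an easy bond to make while one partner is still a 4-fluorophenyl ketone. Ring A of the flavone is a benzene fused to a 4-pyranone across C4a–C8a, with oxygen at C5 and C7 and hydrogen at C6 and C8, so its carbons C5–C8 can come from a two-carbon ketene attached to the pyranone carbon that becomes C8a and from a two-carbon oxygenated terminal alkyne, the ketene oxygen ending as the chelated 5-OH. Groups that need care are the diazoketone and ynol ether of that step, the aryl bromide that marks the future C1' (light, organolithiums), the 4-pyranone (hydroxide, hard nucleophiles) and the flavone C2=C3 bond in the final hydrogenolysis.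

## Retrosynthesis

**34 from 33.** The four O–benzyl bonds are cut. One protecting group on every phenol means a single neutral hydrogenolysis ends the synthesis, with no acid or base near C2. The methyl ether is already in place in 33, so no late differentiation of ring A oxygens is asked for.

**33 from 28 and 32.** The C2–C1' bond of the flavanone is cut. The neighbouring cut, the diaryl ether, would need an etherification between two hindered, electron-rich rings in the presence of a racemisable flavanone. Closing ring C by oxa-Michael addition would make the stereocentre under reversible conditions. The chosen cut gives an achiral chromone 32, two steps from a commercial ketone, and a boronic acid 28 that already contains the whole flavone half. The forward reaction must transfer the aryl group to one face of the unsubstituted C2 of 32 under catalyst control, in water-tolerant, near-neutral conditions, and leave the 2-aryl-substituted enone inside 28 untouched.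

**28 from 26 from 24.** The C–B bond is traced to the C–Br bond and the two benzyl ethers to the silyl ether and phenol of 24. Bromine is chosen as the tag for C1' because it is inert to SNAr, enolate chemistry and filtered light, yet is converted to boron in one operation. The forward steps ask only that the chelated 5-OH be alkylated.

**24 from 14 and 19.** Four bonds of the carbocycle are cut: C8–C8a, C7–C8, C5–C6 and C4a–C5. The classical cut through the pyranone ring starts from a ring that already holds three oxygens. It needs those oxygens differentiated and needs the diaryl ether partner as a separate acyl or formyl component. It is admittedly richer in precedent. The carbocycle cut is preferred because one acetyl group then serves twice: it activates the SNAr that makes the diaryl ether and it becomes C2 and C3 of the flavone. In addition, 5-OH and 7-O emerge already differentiated, free and silylated. The precursors are a diazoketone 14 built by enolate chemistry and a two-carbon alkyne 19. The forward reaction must generate a pyranonylketene cleanly, trap it with the ynol ether in one regiochemical sense, and close onto pyranone C3.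

**14 from 12 from 11 from 8 and 9.** The diazo carbon is removed from the acyl group, the acid is traced to its ethyl ester, and the pyranone is opened at O1–C2 and at the C–C bond to the oxalyl carbon. This leaves the 1,3-diketone 8 and diethyl oxalate 9, which supplies the future C8a and C5. The forward steps are a terminal Claisen condensation of a diketone dianion, acid cyclodehydration, a controlled saponification and a diazomethylation.

**8 from 6 and 7; 6 from 4 and 5; 4 from 2 from 1.** The diketone is cut at the acetyl C–C bond (Claisen condensation with 7, which supplies C4 and C4a). The diaryl ether is cut at the bond to the fluorinated ring (SNAr on 5). The phenol 4 is traced through the formate of a Baeyer–Villiger oxidation to the benzylated aldehyde 2 and on to 1. Each cut removes one simple commercial piece, and each forward step is standard.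

**19 from 15 and 16.** The O–Si bond and the C–O bond of the ynol ether are cut. Oxygen is put on the acetylide carbon electrophilically and the ynolate is silylated on oxygen by the bulky triflate 16.

**32 from 30 from 29.** The chromone is opened at O1–C2 and C2–C3 to the mono-benzylated ketone 30, which comes from 29 by one alkylation. 29 already carries the methyl ether at the future C7.

## Roads not taken

Alternative 1: The flavanone is cut at C3–C4. In the forward direction the 2-aryl-1,3-dithiane A1, which carries the (R)-configured 2-aryl-2-aryloxyethyl tosylate side chain, is deprotonated with LiN(iPr)2. The carbanion displaces the primary tosylate and closes ring C as the C4 dithioketal A2.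
- Merits: the stereocentre comes from a secondary carbinol of secure configuration and is not a reacting centre in the ring closure. C4 stays masked, so chalcone-type racemisation is impossible until the end.
- Weak points: the C2–H of A1 is benzylic and α to an aryloxy group, and a strong amide base can remove it. β-Elimination of the tosylate competes with a six-membered ring closure onto a hindered carbanion. Unmasking C4 needs oxidative or thiophilic reagents in the presence of electron-rich rings. The whole flavone half must still be built from the aryl bromide of A2, on a substrate that by then contains the flavanone.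
- Comparison: in certainty of configuration this road is better than the chosen plan, which relies on catalytic face selection on a large substrate. Against that the chosen plan sets the stereocentre in the penultimate step with every carbon in place, and is far shorter after the ring-forming event.

Alternative 2: The flavan is cut at O1–C8a. The (S)-carbinol A3 would cyclise onto the ring A aryl bromide with palladium diacetate and a hindered di-tert-butyl(biaryl)phosphine to give the flavan A4. The stereocentre is not involved, so configuration is retained.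
- Merits: intramolecular aryl ether formation to chromans is reliable, and the carbinol is available by asymmetric ketone reduction.
- Weak points: the palladium alkoxide of a secondary benzylic alcohol is prone to β-hydride elimination, and the aryl bromide sits on a doubly donor-substituted ring. A4 has the wrong oxidation state at C4. Oxidation there must beat oxidation at C2–H, which is benzylic and α to oxygen, and at the benzyl ether. One of two methyl ethers on ring A must then be removed selectively, and the flavone must still be built from the tert-butyl ester.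
- Comparison: the ring closure itself is at least as dependable as any single step of the chosen plan. The chosen plan, however, carries the correct oxidation level and the correct ring A ethers throughout and needs no late C–H oxidation.

Alternative 3: The flavanone is cut at C2–C3. The diazoketone A5 would lose N2 on Rh2(PTTL)4 (dirhodium tetrakis(N-phthaloyl-tert-leucinate), enantiomer chosen for the required C2 configuration), and the carbenoid carbon would insert into the benzylic O–CH2 bond to give A6, forming ring C and the stereocentre together.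
- Merits: it is the most convergent of all the plans. The full skeleton is assembled by a simple O-benzylation and the last skeletal bond and the stereocentre are made in one catalytic step. In step economy after fragment union it is clearly better than the chosen plan.
- Weak points: a diazomethyl ketone gives an acceptor-only carbenoid of low selectivity. Six-membered ring insertion is disfavoured against attack by the neighbouring ether oxygen, which leads to a five-membered oxonium ylide and a Stevens shift, and against addition to the adjacent arene. Enantiocontrol for this carbenoid class is not dependable.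
- Comparison: the chosen plan sets against this convergence an enantioselective step with direct precedent on chromones, and a benzannulation whose elementary steps are each known and which is carried out early on a small intermediate.

Key step: step 9

## Route

Remark on the chemistry (assumption): the chromone face attacked under the (S)-configured bisphosphine in step 14 is assigned by analogy with cyclohexenone under (S)-biaryl bisphosphines, which corresponds to (2S). If a model addition shows the opposite sense, the (R)-ligand is used with no other change. Diazomethane is used as a separately prepared ether solution.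

Step 1
Reactants: 1 5-bromo-2-hydroxybenzaldehyde
Product: 2 2-(benzyloxy)-5-bromobenzaldehyde
Conditions: BnBr, K2CO3, DMF, 20 °C
Reagents that add atoms: benzyl bromide, BrCc1ccccc1
Why: Williamson etherification of an acidic ortho-formyl phenol; benzyl is the one protecting group that the last step removes from every phenol.

Step 2
Reactants: 2 2-(benzyloxy)-5-bromobenzaldehyde
Product: 4 2-(benzyloxy)-5-bromophenol, via aryl formate 3 (not isolated)
Conditions: mCPBA, CH2Cl2, 20 °C; then K2CO3 (cat.), MeOH, 20 °C
Reagents that add atoms: 3-chloroperoxybenzoic acid, OOC(=O)c1cccc(Cl)c1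
Why: Baeyer–Villiger (Dakin-type) oxidation in which the ortho-alkoxyaryl group migrates in preference to hydrogen; methanolysis of the formate frees the phenol ortho to the benzyl ether and meta to bromine, as the diaryl ether requires.

Step 3
Reactants: 4 2-(benzyloxy)-5-bromophenol; 5 4'-fluoroacetophenone
Product: 6 1-{4-[2-(benzyloxy)-5-bromophenoxy]phenyl}ethan-1-one
Conditions: K2CO3, DMAc, 130 °C
Reagents that add atoms: none
Why: SNAr displacement of fluoride activated by the para-acetyl group; the bromide on the nucleophile is on an unactivated ring and should not react.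

Step 4
Reactants: 6 1-{4-[2-(benzyloxy)-5-bromophenoxy]phenyl}ethan-1-one; 7 ethyl acetate
Product: 8 1-{4-[2-(benzyloxy)-5-bromophenoxy]phenyl}butane-1,3-dione
Conditions: NaH, THF, 65 °C; then aq. HCl
Reagents that add atoms: none
Why: Crossed Claisen condensation of the methyl ketone enolate with ethyl acetate, driven to completion by deprotonation of the 1,3-diketone formed.

Step 5
Reactants: 8 1-{4-[2-(benzyloxy)-5-bromophenoxy]phenyl}butane-1,3-dione; 9 diethyl oxalate
Product: 11 ethyl 6-{4-[2-(benzyloxy)-5-bromophenoxy]phenyl}-4-oxo-4H-pyran-2-carboxylate, via triketo ester 10 (not isolated)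
Conditions: LiN(iPr)2 (3 equiv), THF, −78 → 0 °C; 9, −78 °C; aq. HCl; then TsOH·H2O, toluene, 80 °C
Reagents that add atoms: none
Why: The 1,3-diketone dianion reacts at its terminal, more basic carbon with the oxalate (Claisen condensation); acid-catalysed attack of the aryl ketone enol oxygen on the 2-keto group and dehydration then give the 4-pyranone, the classical route to 6-arylcomanic esters.

Step 6
Reactants: 11 ethyl 6-{4-[2-(benzyloxy)-5-bromophenoxy]phenyl}-4-oxo-4H-pyran-2-carboxylate
Product: 12 6-{4-[2-(benzyloxy)-5-bromophenoxy]phenyl}-4-oxo-4H-pyran-2-carboxylic acid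
Conditions: LiOH (1.2 equiv), THF/H2O, 0 °C; then 1 M HCl
Reagents that add atoms: lithium hydroxide, [Li+].[OH-]
Why: Saponification of an ester activated by the electron-poor ring should be fast at 0 °C; any hydroxide addition to the pyranone is reversed on acidification, which recloses the ring.

Step 7
Reactants: 12 6-{4-[2-(benzyloxy)-5-bromophenoxy]phenyl}-4-oxo-4H-pyran-2-carboxylic acid
Product: 14 2-{4-[2-(benzyloxy)-5-bromophenoxy]phenyl}-6-(2-diazoacetyl)-4H-pyran-4-one, via mixed anhydride 13 (not isolated)
Conditions: iBuOCOCl, N-methylmorpholine, THF, −15 °C; then CH2N2, Et2O, 0 °C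
Reagents that add atoms: diazomethane, C=[N+]=[N-]
Why: Acylation of diazomethane by a mixed carbonic anhydride (first stage of the Arndt–Eistert sequence); no HCl or chlorinating agent is present that could attack the pyranone oxygen or the diazoketone.

Step 8
Reactants: 15 acetylene; 16 triisopropylsilyl trifluoromethanesulfonate
Product: 19 (triisopropylsiloxy)acetylene, via lithium acetylide 17 (not isolated), via lithium ethynolate 18 (not isolated)
Conditions: n-BuLi, THF, −78 °C; LiOOtBu (from tBuOOH, LiN(SiMe3)2), −78 → −20 °C; then 16, −78 → 0 °C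
Reagents that add atoms: tert-butyl hydroperoxide, CC(C)(C)OO
Why: Electrophilic oxygen transfer from lithium tert-butyl peroxide to a lithium acetylide gives the ynolate, and the bulky silyl triflate silylates it on oxygen, not carbon; this is the standard preparation of 1-siloxyalkynes from terminal alkynes, applied here to the parent alkyne.

Step 9
Reactants: 14 2-{4-[2-(benzyloxy)-5-bromophenoxy]phenyl}-6-(2-diazoacetyl)-4H-pyran-4-one; 19 (triisopropylsiloxy)acetylene
Product: 24 2-{4-[2-(benzyloxy)-5-bromophenoxy]phenyl}-5-hydroxy-7-[(triisopropylsilyl)oxy]-4H-chromen-4-one, via pyranonylketene 20 (not isolated), via siloxycyclobutenone 21 (not isolated), via dienylketene 22 (not isolated), via cyclohexadienone tautomer 23 (not isolated)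
Conditions: 19 (2.5 equiv), hν (365 nm LEDs, Pyrex), ClCH2CH2Cl, 20 °C; then 80 °C
Reagents that add atoms: none
Why: Light absorbed by the diazoketone expels N2 and the pyranonyl group shifts to the former diazo carbon (Wolff rearrangement), giving ketene 20, which the electron-rich alkyne 19 traps in a [2+2] cycloaddition as cyclobutenone 21. Warming opens 21 by reversible four-electron electrocyclic cleavage to dienylketene 22, and only the isomer that turns the pyranone inward can react further. The carbocycle of the flavone is closed by six-electron electrocyclisation of 22, the ketene carbon bonding to pyranone C3 (flavone C4a–C5), and enolisation of dienone 23 to the chelated phenol makes the sequence irreversible. The closest known reaction type is the Danheiser benzannulation in its photochemical Wolff variant, established for aryl and heteroaryl diazomethyl ketones with siloxyalkynes; a 4-pyranone as the heteroaryl unit extends the scope, not the mechanism. No stereocentre is formed. The regiochemistry needed (hydroxyl at C5, siloxy at C7) follows from the polarisation of the ynol ether, whose unsubstituted carbon attacks the ketene carbonyl carbon, and from C3 being the only pyranone position next to the ketene-bearing carbon. Chemoselectivity rests on the wavelength: light near 365 nm reaches the diazoketone band but is expected to spare the aryl bromide and most of the aryl-pyranone absorption.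

Step 10
Reactants: 24 2-{4-[2-(benzyloxy)-5-bromophenoxy]phenyl}-5-hydroxy-7-[(triisopropylsilyl)oxy]-4H-chromen-4-one
Product: 26 5,7-bis(benzyloxy)-2-{4-[2-(benzyloxy)-5-bromophenoxy]phenyl}-4H-chromen-4-one, via dihydroxyflavone 25 (not isolated)
Conditions: Bu4NF, THF, 0 °C; then BnBr, K2CO3, DMF, 65 °C
Reagents that add atoms: benzyl bromide, BrCc1ccccc1
Why: Fluoride cleaves the silyl ether of the acidic 7-phenol; benzyl bromide with K2CO3 in warm DMF then alkylates both the 7-phenoxide and the chelated 5-OH (Williamson etherification), so that all phenols carry the same group.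

Step 11
Reactants: 26 5,7-bis(benzyloxy)-2-{4-[2-(benzyloxy)-5-bromophenoxy]phenyl}-4H-chromen-4-one
Product: 28 {4-(benzyloxy)-3-[4-(5,7-bis(benzyloxy)-4-oxo-4H-chromen-2-yl)phenoxy]phenyl}boronic acid, via pinacol boronate 27 (not isolated)
Conditions: B2pin2, PdCl2(dppf), KOAc, dioxane, 90 °C; then NaIO4, NH4OAc, acetone/H2O, 20 °C
Reagents that add atoms: bis(pinacolato)diboron, CC1(C)OB(OC1(C)C)B1OC(C)(C)C(C)(C)O1; water, O
Why: Miyaura borylation of the aryl bromide; periodate then cleaves the pinacol as the ester hydrolyses and gives the free boronic acid, which transmetalates to rhodium faster than the ester.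

Step 12
Reactants: 29 1-(2,6-dihydroxy-4-methoxyphenyl)ethan-1-one
Product: 30 1-[2-(benzyloxy)-6-hydroxy-4-methoxyphenyl]ethan-1-one
Conditions: BnBr (1.05 equiv), K2CO3, acetone, 56 °C
Reagents that add atoms: benzyl bromide, BrCc1ccccc1
Why: Mono-O-benzylation (Williamson etherification); after the first alkylation the remaining hydroxyl is locked in a hydrogen bond to the acetyl group and reacts much more slowly, so one equivalent of bromide should stop at 30.

Step 13
Reactants: 30 1-[2-(benzyloxy)-6-hydroxy-4-methoxyphenyl]ethan-1-one
Product: 32 5-(benzyloxy)-7-methoxy-4H-chromen-4-one, via enaminone 31 (not isolated)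
Conditions: Me2NCH(OMe)2, toluene, 100 °C; then HCl, CH2Cl2, 20 °C
Reagents that add atoms: N,N-dimethylformamide dimethyl acetal, COC(OC)N(C)C
Why: Condensation of the methyl ketone with the formamide acetal gives the enaminone; acid-promoted addition of the phenol to its β-carbon and loss of dimethylamine close the chromone (standard enaminone chromone synthesis).

Step 14
Reactants: 28 {4-(benzyloxy)-3-[4-(5,7-bis(benzyloxy)-4-oxo-4H-chromen-2-yl)phenoxy]phenyl}boronic acid; 32 5-(benzyloxy)-7-methoxy-4H-chromen-4-one
Product: 33 (2S)-5-(benzyloxy)-2-{4-(benzyloxy)-3-[4-(5,7-bis(benzyloxy)-4-oxo-4H-chromen-2-yl)phenoxy]phenyl}-7-methoxy-2,3-dihydro-4H-chromen-4-one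
Conditions: [RhOH(cod)]2 (cat.), (S)-MeO-F12-BIPHEP [(S)-6,6'-dimethoxy-2,2'-bis{bis(3,4,5-trifluorophenyl)phosphino}-1,1'-biphenyl], 32 (2.5 equiv), toluene/H2O, 30 °C
Reagents that add atoms: none
Why: Rhodium-catalysed asymmetric conjugate addition of an arylboronic acid to a chromone (Hayashi–Miyaura reaction), a known route to flavanones including oxygenated ring A patterns; the electron-poor bisphosphine speeds insertion of the electron-rich chromone and water protonates the rhodium enolate without opening ring C. The new C2 stereocentre is set by the ligand, which should direct the aryl–rhodium to the chromone face that gives (2S), and the 2-aryl-substituted enone of the flavone unit is too hindered to compete.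

Step 15
Reactants: 33 (2S)-5-(benzyloxy)-2-{4-(benzyloxy)-3-[4-(5,7-bis(benzyloxy)-4-oxo-4H-chromen-2-yl)phenoxy]phenyl}-7-methoxy-2,3-dihydro-4H-chromen-4-one
Product: 34 (2S)-2-{3-[4-(5,7-dihydroxy-4-oxo-4H-chromen-2-yl)phenoxy]-4-hydroxyphenyl}-5-hydroxy-7-methoxy-2,3-dihydro-4H-chromen-4-one
Conditions: H2 (1 atm), Pd/C, THF/MeOH, 20 °C
Reagents that add atoms: none
Why: Hydrogenolysis of four aryl benzyl ethers under neutral conditions; benzyl C–O cleavage is expected to be much faster than reduction of the flavone C2=C3 bond or hydrogenolysis of the flavanone C2–O1 bond, and C2 is not exposed to acid or base.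

## Compound list

1 | 5-bromo-2-hydroxybenzaldehyde | O=Cc1cc(Br)ccc1O | starting material
2 | 2-(benzyloxy)-5-bromobenzaldehyde | O=Cc1cc(Br)ccc1OCc1ccccc1 | intermediate
3 | 2-(benzyloxy)-5-bromophenyl formate | O=COc1cc(Br)ccc1OCc1ccccc1 | intermediate
4 | 2-(benzyloxy)-5-bromophenol | Oc1cc(Br)ccc1OCc1ccccc1 | intermediate
5 | 4'-fluoroacetophenone | CC(=O)c1ccc(F)cc1 | starting material
6 | 1-{4-[2-(benzyloxy)-5-bromophenoxy]phenyl}ethan-1-one | CC(=O)c1ccc(Oc2cc(Br)ccc2OCc2ccccc2)cc1 | intermediate
7 | ethyl acetate | CCOC(C)=O | starting material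
8 | 1-{4-[2-(benzyloxy)-5-bromophenoxy]phenyl}butane-1,3-dione | CC(=O)CC(=O)c1ccc(Oc2cc(Br)ccc2OCc2ccccc2)cc1 | intermediate
9 | diethyl oxalate | CCOC(=O)C(=O)OCC | starting material
10 | ethyl 6-{4-[2-(benzyloxy)-5-bromophenoxy]phenyl}-2,4,6-trioxohexanoate | CCOC(=O)C(=O)CC(=O)CC(=O)c1ccc(Oc2cc(Br)ccc2OCc2ccccc2)cc1 | intermediate
11 | ethyl 6-{4-[2-(benzyloxy)-5-bromophenoxy]phenyl}-4-oxo-4H-pyran-2-carboxylate | CCOC(=O)c1cc(=O)cc(-c2ccc(Oc3cc(Br)ccc3OCc3ccccc3)cc2)o1 | intermediate
12 | 6-{4-[2-(benzyloxy)-5-bromophenoxy]phenyl}-4-oxo-4H-pyran-2-carboxylic acid | OC(=O)c1cc(=O)cc(-c2ccc(Oc3cc(Br)ccc3OCc3ccccc3)cc2)o1 | intermediate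
13 | isobutyl carbonic anhydride of acid 12 | CC(C)COC(=O)OC(=O)c1cc(=O)cc(-c2ccc(Oc3cc(Br)ccc3OCc3ccccc3)cc2)o1 | intermediate
14 | 2-{4-[2-(benzyloxy)-5-bromophenoxy]phenyl}-6-(2-diazoacetyl)-4H-pyran-4-one | [N-]=[N+]=CC(=O)c1cc(=O)cc(-c2ccc(Oc3cc(Br)ccc3OCc3ccccc3)cc2)o1 | intermediate
15 | acetylene | C#C | starting material
16 | triisopropylsilyl trifluoromethanesulfonate | CC(C)[Si](C(C)C)(C(C)C)OS(=O)(=O)C(F)(F)F | starting material
17 | lithium acetylide | [Li+].[C-]#C | intermediate
18 | lithium ethynolate | [Li+].[O-]C#C | intermediate
19 | (triisopropylsiloxy)acetylene | C#CO[Si](C(C)C)(C(C)C)C(C)C | intermediate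
20 | (6-{4-[2-(benzyloxy)-5-bromophenoxy]phenyl}-4-oxo-4H-pyran-2-yl)ketene | O=C=Cc1cc(=O)cc(-c2ccc(Oc3cc(Br)ccc3OCc3ccccc3)cc2)o1 | intermediate
21 | 4-(6-{4-[2-(benzyloxy)-5-bromophenoxy]phenyl}-4-oxo-4H-pyran-2-yl)-3-[(triisopropylsilyl)oxy]cyclobut-2-en-1-one | O=C1C=C(O[Si](C(C)C)(C(C)C)C(C)C)C1c1cc(=O)cc(-c2ccc(Oc3cc(Br)ccc3OCc3ccccc3)cc2)o1 | intermediate
22 | 4-(6-aryl-4-oxo-4H-pyran-2-yl)-3-[(triisopropylsilyl)oxy]buta-1,3-dien-1-one, pyranone cis to the ketenyl carbon | O=C=C/C(O[Si](C(C)C)(C(C)C)C(C)C)=C\c1cc(=O)cc(-c2ccc(Oc3cc(Br)ccc3OCc3ccccc3)cc2)o1 | intermediate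
23 | 4a-H cyclohexadienone tautomer of 24 (racemic at C4a) | O=C1C=C(O[Si](C(C)C)(C(C)C)C(C)C)C=C2OC(c3ccc(Oc4cc(Br)ccc4OCc4ccccc4)cc3)=CC(=O)C12 | intermediate
24 | 2-{4-[2-(benzyloxy)-5-bromophenoxy]phenyl}-5-hydroxy-7-[(triisopropylsilyl)oxy]-4H-chromen-4-one | O=c1cc(-c2ccc(Oc3cc(Br)ccc3OCc3ccccc3)cc2)oc2cc(O[Si](C(C)C)(C(C)C)C(C)C)cc(O)c12 | intermediate
25 | 2-{4-[2-(benzyloxy)-5-bromophenoxy]phenyl}-5,7-dihydroxy-4H-chromen-4-one | O=c1cc(-c2ccc(Oc3cc(Br)ccc3OCc3ccccc3)cc2)oc2cc(O)cc(O)c12 | intermediate
26 | 5,7-bis(benzyloxy)-2-{4-[2-(benzyloxy)-5-bromophenoxy]phenyl}-4H-chromen-4-one | O=c1cc(-c2ccc(Oc3cc(Br)ccc3OCc3ccccc3)cc2)oc2cc(OCc3ccccc3)cc(OCc3ccccc3)c12 | intermediate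
27 | pinacol ester of boronic acid 28 | CC1(C)OB(c2ccc(OCc3ccccc3)c(Oc3ccc(-c4cc(=O)c5c(OCc6ccccc6)cc(OCc6ccccc6)cc5o4)cc3)c2)OC1(C)C | intermediate
28 | {4-(benzyloxy)-3-[4-(5,7-bis(benzyloxy)-4-oxo-4H-chromen-2-yl)phenoxy]phenyl}boronic acid | OB(O)c1ccc(OCc2ccccc2)c(Oc2ccc(-c3cc(=O)c4c(OCc5ccccc5)cc(OCc5ccccc5)cc4o3)cc2)c1 | intermediate
29 | 1-(2,6-dihydroxy-4-methoxyphenyl)ethan-1-one | COc1cc(O)c(C(C)=O)c(O)c1 | starting material
30 | 1-[2-(benzyloxy)-6-hydroxy-4-methoxyphenyl]ethan-1-one | COc1cc(O)c(C(C)=O)c(OCc2ccccc2)c1 | intermediate
31 | (E)-1-[2-(benzyloxy)-6-hydroxy-4-methoxyphenyl]-3-(dimethylamino)prop-2-en-1-one | COc1cc(O)c(C(=O)/C=C/N(C)C)c(OCc2ccccc2)c1 | intermediate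
32 | 5-(benzyloxy)-7-methoxy-4H-chromen-4-one | COc1cc(OCc2ccccc2)c2c(c1)occc2=O | intermediate
33 | (2S)-5-(benzyloxy)-2-{4-(benzyloxy)-3-[4-(5,7-bis(benzyloxy)-4-oxo-4H-chromen-2-yl)phenoxy]phenyl}-7-methoxy-2,3-dihydro-4H-chromen-4-one | COc1cc(OCc2ccccc2)c2c(c1)O[C@H](c1ccc(OCc3ccccc3)c(Oc3ccc(-c4cc(=O)c5c(OCc6ccccc6)cc(OCc6ccccc6)cc5o4)cc3)c1)CC2=O | intermediate
34 | (2S)-2-{3-[4-(5,7-dihydroxy-4-oxo-4H-chromen-2-yl)phenoxy]-4-hydroxyphenyl}-5-hydroxy-7-methoxy-2,3-dihydro-4H-chromen-4-one | COc1cc(O)c2c(c1)O[C@H](c1ccc(O)c(Oc3ccc(-c4cc(=O)c5c(O)cc(O)cc5o4)cc3)c1)CC2=O | target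

## Step count and risks

Total: 15 steps. Longest linear sequence: 12 steps (1, 2, 3, 4, 5, 6, 7, 9, 10, 11, 14, 15).

**Step 9 (key step).** The aryl-pyranone chromophore may compete for light and photorearrange, or bromine may be lost photolytically, before the Wolff rearrangement is complete. Slow capture of the ketene would lead to its dimerisation. The fallback generates ketene 20 without light. Setting out from 14, Wolff rearrangement catalysed by AgO2CPh and Et3N in aqueous dioxane in the dark would give (6-{4-[2-(benzyloxy)-5-bromophenoxy]phenyl}-4-oxo-4H-pyran-2-yl)acetic acid F1. Treatment of F1 with 1-chloro-N,N,2-trimethylprop-1-en-1-amine in CH2Cl2 at 0 °C would give (6-{4-[2-(benzyloxy)-5-bromophenoxy]phenyl}-4-oxo-4H-pyran-2-yl)acetyl chloride F2. Slow addition of F2 to Et3N and 19 would form 20 by dehydrochlorination and, by the known [2+2] cycloaddition of such ketenes with siloxyacetylenes, cyclobutenone 21. Heating 21 at 80 °C takes the sequence on as in the main route and rejoins it at 24.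

**Step 7.** Diazomethane may undergo 1,3-dipolar cycloaddition to the acyl-substituted C=C bond of the pyranone, or attack at the carbonate carbonyl of 13 may divert material to the methyl ester. The fallback avoids diazomethane and sets out from 8. Its dianion (LiN(iPr)2) would be acylated with methyl 2,2-dimethoxypropanoate to give 1-{4-[2-(benzyloxy)-5-bromophenoxy]phenyl}-6,6-dimethoxyheptane-1,3,5-trione F3. Aqueous acid would close the pyranone of F3 and hydrolyse its ketal to 2-acetyl-6-{4-[2-(benzyloxy)-5-bromophenoxy]phenyl}-4H-pyran-4-one F4. Detrifluoroacetylative diazo transfer would follow: LiN(SiMe3)2 and CF3CO2CH2CF3 at −78 °C would convert F4 into 1-(6-{4-[2-(benzyloxy)-5-bromophenoxy]phenyl}-4-oxo-4H-pyran-2-yl)-4,4,4-trifluorobutane-1,3-dione F5, and methanesulfonyl azide, Et3N and water in MeCN would take F5 on to 14, where the route is rejoined.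

**Step 8.** Monolithium acetylide may disproportionate to the insoluble dilithium salt before oxygen transfer, and the volatile, acid-sensitive ynol ether may be lost on isolation. The fallback runs the benzannulation with commercial ethoxyacetylene, a ketenophile of the same polarisation. Setting out from 14 under the conditions of step 9, it should give 2-{4-[2-(benzyloxy)-5-bromophenoxy]phenyl}-7-ethoxy-5-hydroxy-4H-chromen-4-one F6. BBr3 in CH2Cl2 would cleave the ethyl and benzyl ethers of F6 to 2-[4-(5-bromo-2-hydroxyphenoxy)phenyl]-5,7-dihydroxy-4H-chromen-4-one F7. Tribenzylation of F7 with BnBr and K2CO3 in DMF at 65 °C returns to the route at 26, one step longer.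

**Step 14.** Insertion of the doubly donor-substituted chromone may be slow, so that protodeboronation of 28 consumes the valuable partner. Facial selectivity may be incomplete on this large aryl group, or the enantiomeric purity may erode through reversible opening of ring C. The fallback separates bond formation from stereocontrol. From 28 and 32, [RhOH(cod)]2 without a chiral ligand in dioxane/H2O would give the racemic flavanone F8. Preparative chromatography of F8 on a chiral stationary phase then delivers 33, where the route is rejoined, and the (2R)-configured flavanone F9 is set aside.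

**Step 15.** The flavone C2=C3 bond may be over-reduced, or the benzylic C2–O1 bond of the flavanone may be opened by hydrogenolysis, if debenzylation of the chelated 5-ethers is slow. The fallback is non-reductive debenzylation of 33 with BCl3 and pentamethylbenzene as cation scavenger in CH2Cl2 at −78 °C. It leads directly to 34 and makes no new intermediate.

## Further compounds

F1 | step 9 | (6-{4-[2-(benzyloxy)-5-bromophenoxy]phenyl}-4-oxo-4H-pyran-2-yl)acetic acid | OC(=O)Cc1cc(=O)cc(-c2ccc(Oc3cc(Br)ccc3OCc3ccccc3)cc2)o1
F2 | step 9 | (6-{4-[2-(benzyloxy)-5-bromophenoxy]phenyl}-4-oxo-4H-pyran-2-yl)acetyl chloride | ClC(=O)Cc1cc(=O)cc(-c2ccc(Oc3cc(Br)ccc3OCc3ccccc3)cc2)o1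
F3 | step 7 | 1-{4-[2-(benzyloxy)-5-bromophenoxy]phenyl}-6,6-dimethoxyheptane-1,3,5-trione | CC(OC)(OC)C(=O)CC(=O)CC(=O)c1ccc(Oc2cc(Br)ccc2OCc2ccccc2)cc1
F4 | step 7 | 2-acetyl-6-{4-[2-(benzyloxy)-5-bromophenoxy]phenyl}-4H-pyran-4-one | CC(=O)c1cc(=O)cc(-c2ccc(Oc3cc(Br)ccc3OCc3ccccc3)cc2)o1
F5 | step 7 | 1-(6-{4-[2-(benzyloxy)-5-bromophenoxy]phenyl}-4-oxo-4H-pyran-2-yl)-4,4,4-trifluorobutane-1,3-dione | O=C(CC(=O)C(F)(F)F)c1cc(=O)cc(-c2ccc(Oc3cc(Br)ccc3OCc3ccccc3)cc2)o1
F6 | step 8 | 2-{4-[2-(benzyloxy)-5-bromophenoxy]phenyl}-7-ethoxy-5-hydroxy-4H-chromen-4-one | CCOc1cc(O)c2c(c1)oc(-c1ccc(Oc3cc(Br)ccc3OCc3ccccc3)cc1)cc2=O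
F7 | step 8 | 2-[4-(5-bromo-2-hydroxyphenoxy)phenyl]-5,7-dihydroxy-4H-chromen-4-one | O=c1cc(-c2ccc(Oc3cc(Br)ccc3O)cc2)oc2cc(O)cc(O)c12
F8 | step 14 | racemic 33 | COc1cc(OCc2ccccc2)c2c(c1)OC(c1ccc(OCc3ccccc3)c(Oc3ccc(-c4cc(=O)c5c(OCc6ccccc6)cc(OCc6ccccc6)cc5o4)cc3)c1)CC2=O
F9 | step 14 | (2R)-enantiomer of 33 | COc1cc(OCc2ccccc2)c2c(c1)O[C@@H](c1ccc(OCc3ccccc3)c(Oc3ccc(-c4cc(=O)c5c(OCc6ccccc6)cc(OCc6ccccc6)cc5o4)cc3)c1)CC2=O
F0 | step 15 | none | none
A1 | alternative 1 | (R)-2-{4-(benzyloxy)-3-(4-bromophenoxy)phenyl}-2-[2-(1,3-dithian-2-yl)-5-methoxy-3-(methoxymethoxy)phenoxy]ethyl 4-methylbenzenesulfonate | COc1cc(OCOC)c(C2SCCCS2)c(O[C@H](c2ccc(OCc3ccccc3)c(Oc3ccc(Br)cc3)c2)COS(=O)(=O)c2ccc(C)cc2)c1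
A2 | alternative 1 | (2S)-flavanone C4 1,3-dithiane ketal with 5-O-methoxymethyl, 7-O-methyl, 4'-O-benzyl and 3'-O-(4-bromophenyl) groups | COc1cc(OCOC)c2c(c1)O[C@H](c1ccc(OCc3ccccc3)c(Oc3ccc(Br)cc3)c1)CC21SCCCS1
A3 | alternative 2 | tert-butyl 4-{2-(benzyloxy)-5-[(1S)-3-(2-bromo-4,6-dimethoxyphenyl)-1-hydroxypropyl]phenoxy}benzoate | COc1cc(OC)c(CC[C@H](O)c2ccc(OCc3ccccc3)c(Oc3ccc(C(=O)OC(C)(C)C)cc3)c2)c(Br)c1
A4 | alternative 2 | tert-butyl 4-{2-(benzyloxy)-5-[(2S)-5,7-dimethoxychroman-2-yl]phenoxy}benzoate | COc1cc(OC)c2c(c1)O[C@H](c1ccc(OCc3ccccc3)c(Oc3ccc(C(=O)OC(C)(C)C)cc3)c1)CC2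
A5 | alternative 3 | 2-diazo-1-{2-[(aryl)methoxy]-4-methoxy-6-[(triisopropylsilyl)oxy]phenyl}ethan-1-one, aryl = 4-(benzyloxy)-3-[4-(5,7-bis(benzyloxy)-4-oxo-4H-chromen-2-yl)phenoxy]phenyl | COc1cc(O[Si](C(C)C)(C(C)C)C(C)C)c(C(=O)C=[N+]=[N-])c(OCc2ccc(OCc3ccccc3)c(Oc3ccc(-c4cc(=O)c5c(OCc6ccccc6)cc(OCc6ccccc6)cc5o4)cc3)c2)c1
A6 | alternative 3 | 5-O-triisopropylsilyl tri-O-benzyl ether of (2S)-34 | COc1cc(O[Si](C(C)C)(C(C)C)C(C)C)c2c(c1)O[C@H](c1ccc(OCc3ccccc3)c(Oc3ccc(-c4cc(=O)c5c(OCc6ccccc6)cc(OCc6ccccc6)cc5o4)cc3)c1)CC2=O
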